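**Retrosynthetic overview**
- The target is epimesquitol-(4β→6)-teracacidin: an upper 2,3-cis-3,4-trans flavan-3-ol joined through C4 to C6 of an all-cis flavan-3,4-diol.
- Key disconnection: the O1–C2 bond of each pyran ring (ring C), closed by oxidative oxa-cyclisation of a 2'-hydroxychalcone (Algar–Flynn–Oyamada). Both chalcones come from one benzylated gallacetophenone and a benzaldehyde.
- The flat flavonols then receive their stereocentres by a new all-cis asymmetric hydrogenation, which gives the (2R,3R,4R) flavan-3,4-diols of both units.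
- The interflavanyl C4–C6 bond is made last, from the 4β-benzylsulfanyl upper unit and the lower diol (silver-promoted), followed by global hydrogenolysis.
- Ring order: rings A and B are bought; upper ring C, then lower ring C, then union of the two flavan units.

Assumption: with the (R,R) ligand SINpEt·HBF4 (1,3-bis[(1R)-1-(naphthalen-1-yl)ethyl]-4,5-dihydroimidazolium tetrafluoroborate) hydrogen is taken to add to the face that gives the (2R,3R,4R) diols; if a first run shows the opposite sense, the (S,S) ligand is used and nothing else changes.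

**Step 1**
Reactants: 1 1-(2,3,4-trihydroxyphenyl)ethan-1-one (gallacetophenone)
Product: 2 1-[3,4-bis(benzyloxy)-2-hydroxyphenyl]ethan-1-one
Conditions: BnBr (2.1 equiv), K2CO3 (2.2 equiv), acetone, reflux, 12 h
Reagents that add atoms: benzyl bromide, BrCc1ccccc1
Why: Williamson etherification in which the 2-OH, locked in a hydrogen bond to the acetyl carbonyl, stays free, so that only the 3- and 4-OH are benzylated.

**Step 2**
Reactants: 2 1-[3,4-bis(benzyloxy)-2-hydroxyphenyl]ethan-1-one; 3 3,4-bis(benzyloxy)benzaldehyde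
Product: 6 7,8-bis(benzyloxy)-2-[3,4-bis(benzyloxy)phenyl]-3-hydroxy-4H-chromen-4-one, via chalcone 4 (not isolated), via trans-dihydroflavonol 5 (not isolated)
Conditions: KOH, EtOH/THF, rt, 24 h; then 30% aq. H2O2, 0 °C to rt, 4 h
Reagents that add atoms: hydrogen peroxide, OO
Why: Claisen–Schmidt condensation gives the (E)-chalcone, and alkaline peroxide then effects the Algar–Flynn–Oyamada oxidative cyclisation, in which the 2'-phenoxide closes ring C by forming the O1–C2 bond, peroxide supplies the C3 oxygen and the dihydroflavonol is dehydrogenated to the flavonol (no 6'-substituent, so no aurone).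

**Step 3**
Reactants: 6 7,8-bis(benzyloxy)-2-[3,4-bis(benzyloxy)phenyl]-3-hydroxy-4H-chromen-4-one
Product: 8 (2R,3R,4R)-7,8-bis(benzyloxy)-2-[3,4-bis(benzyloxy)phenyl]chromane-3,4-diol, via cis-dihydroflavonol 7 (not isolated)
Conditions: [Ru(cod)(2-methylallyl)2] (5 mol%), (R,R)-SINpEt·HBF4 (10 mol%), KOtBu (10 mol%), n-hexane, 70 °C, 16 h; then 6, H2 (120 bar), toluene, 40 °C, 48 h
Reagents that add atoms: none
Why: Proposed new method: ruthenium–NHC-catalysed all-cis asymmetric hydrogenation of a 3-hydroxyflavone, in which the chiral carbene–ruthenium hydride binds one face of the planar pyranone, adds H2 syn across the enol C2=C3 bond to give cis-dihydroflavonol 7 (sets C2 and C3) and then reduces the neighbouring ketone from the same face, which is also the substrate-preferred face because hydride enters anti to the axial 3-OH (sets C4), so that aryl, 3-OH and 4-OH end up all cis as (2R,3R,4R); the base is consumed in forming the carbene, so 7 should not epimerise at C3 before it is reduced; the closest known reaction type is the Ru–SINpEt hydrogenation of flavones and chromones to cis-flavan-4-ols, and the racemic all-cis hydrogenation of flavonols over Raney Ni is classical.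

**Step 4**
Reactants: 8 (2R,3R,4R)-7,8-bis(benzyloxy)-2-[3,4-bis(benzyloxy)phenyl]chromane-3,4-diol
Product: 9 (2R,3S,4S)-4-(benzylsulfanyl)-7,8-bis(benzyloxy)-2-[3,4-bis(benzyloxy)phenyl]chroman-3-ol
Conditions: BnSH (5 equiv), BF3·OEt2 (0.2 equiv), CH2Cl2, −20 to 0 °C, 1 h
Reagents that add atoms: benzyl mercaptan (phenylmethanethiol), SCc1ccccc1
Why: Acid-catalysed SN1 thiolysis of the benzylic 4-OH through the C4 cation stabilised by O1 and the para 7-benzyloxy group; the thiol enters anti to the axial 3-OH, as is the rule for 2,3-cis flavans, giving the 4β (3,4-trans) thioether (the C3 descriptor changes by CIP ranking only).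

**Step 5**
Reactants: 2 1-[3,4-bis(benzyloxy)-2-hydroxyphenyl]ethan-1-one; 10 4-(benzyloxy)benzaldehyde
Product: 13 7,8-bis(benzyloxy)-2-[4-(benzyloxy)phenyl]-3-hydroxy-4H-chromen-4-one, via chalcone 11 (not isolated), via trans-dihydroflavonol 12 (not isolated)
Conditions: KOH, EtOH/THF, rt, 24 h; then 30% aq. H2O2, 0 °C to rt, 4 h
Reagents that add atoms: hydrogen peroxide, OO
Why: Same one-pot Claisen–Schmidt condensation and Algar–Flynn–Oyamada oxidative cyclisation as in step 2, closing the lower ring C through the O1–C2 bond.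

**Step 6**
Reactants: 13 7,8-bis(benzyloxy)-2-[4-(benzyloxy)phenyl]-3-hydroxy-4H-chromen-4-one
Product: 15 (2R,3R,4R)-7,8-bis(benzyloxy)-2-[4-(benzyloxy)phenyl]chromane-3,4-diol, via cis-dihydroflavonol 14 (not isolated)
Conditions: [Ru(cod)(2-methylallyl)2] (5 mol%), (R,R)-SINpEt·HBF4 (10 mol%), KOtBu (10 mol%), n-hexane, 70 °C, 16 h; then 13, H2 (120 bar), toluene, 40 °C, 48 h
Reagents that add atoms: none
Why: Proposed new method: the same ruthenium–NHC all-cis asymmetric hydrogenation as in step 3 (face-selective syn addition of H2 to the enol C2=C3 bond to give 14, then same-face, substrate-matched reduction of the ketone anti to the axial 3-OH), here setting all three stereocentres of the lower unit as (2R,3R,4R); the closest known reaction type is the Ru–SINpEt hydrogenation of flavones to cis-flavan-4-ols.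

**Step 7**
Reactants: 9 (2R,3S,4S)-4-(benzylsulfanyl)-7,8-bis(benzyloxy)-2-[3,4-bis(benzyloxy)phenyl]chroman-3-ol; 15 (2R,3R,4R)-7,8-bis(benzyloxy)-2-[4-(benzyloxy)phenyl]chromane-3,4-diol (3 equiv, excess recovered)
Product: 16 (2R,3R,4R)-7,8-bis(benzyloxy)-2-[4-(benzyloxy)phenyl]-6-{(2R,3R,4R)-7,8-bis(benzyloxy)-2-[3,4-bis(benzyloxy)phenyl]-3-hydroxychroman-4-yl}chromane-3,4-diol
Conditions: AgBF4 (2.5 equiv), THF, 0 °C, dark, slow addition of 9, 1 h
Reagents that add atoms: none
Why: Thiophile-promoted Friedel–Crafts interflavanyl coupling in which monovalent silver removes the benzylthio group and C6 of 15 (para to O1 and ortho to the 7-benzyloxy group, the only doubly activated free position) attacks the C4 cation anti to the axial 3-OH, which sets the upper C4 centre as 4β (3,4-trans), while the thiophile leaves the free 4-OH of 15 untouched and THF buffers the acid released.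

**Step 8**
Reactants: 16 (2R,3R,4R)-7,8-bis(benzyloxy)-2-[4-(benzyloxy)phenyl]-6-{(2R,3R,4R)-7,8-bis(benzyloxy)-2-[3,4-bis(benzyloxy)phenyl]-3-hydroxychroman-4-yl}chromane-3,4-diol
Product: 17 (2R,3R,4R)-6-[(2R,3R,4S)-2-(3,4-dihydroxyphenyl)-3,7,8-trihydroxychroman-4-yl]-2-(4-hydroxyphenyl)chromane-3,4,7,8-tetrol
Conditions: H2 (1 atm), Pd(OH)2/C, THF/MeOH (1:1), rt, 3 h; filter under argon, Sephadex LH-20
Reagents that add atoms: none
Why: Hydrogenolysis of the seven aryl benzyl ethers is much faster under neutral conditions than loss of the free secondary benzylic 4-OH or cleavage of the C4–C6 bond, and no stereocentre is touched.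

**Compound list**
1 | 1-(2,3,4-trihydroxyphenyl)ethan-1-one (gallacetophenone) | CC(=O)c1ccc(O)c(O)c1O | starting material
2 | 1-[3,4-bis(benzyloxy)-2-hydroxyphenyl]ethan-1-one | CC(=O)c1ccc(OCc2ccccc2)c(OCc2ccccc2)c1O | intermediate
3 | 3,4-bis(benzyloxy)benzaldehyde | O=Cc1ccc(OCc2ccccc2)c(OCc2ccccc2)c1 | starting material
4 | (E)-1-[3,4-bis(benzyloxy)-2-hydroxyphenyl]-3-[3,4-bis(benzyloxy)phenyl]prop-2-en-1-one | O=C(/C=C/c1ccc(OCc2ccccc2)c(OCc2ccccc2)c1)c1ccc(OCc2ccccc2)c(OCc2ccccc2)c1O | intermediate (not isolated)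
5 | rac-(2R,3R)-7,8-bis(benzyloxy)-2-[3,4-bis(benzyloxy)phenyl]-3-hydroxychroman-4-one (2,3-trans; racemic, one enantiomer drawn) | O=C1c2ccc(OCc3ccccc3)c(OCc3ccccc3)c2O[C@H](c2ccc(OCc3ccccc3)c(OCc3ccccc3)c2)[C@H]1O | intermediate (not isolated)
6 | 7,8-bis(benzyloxy)-2-[3,4-bis(benzyloxy)phenyl]-3-hydroxy-4H-chromen-4-one | O=c1c(O)c(-c2ccc(OCc3ccccc3)c(OCc3ccccc3)c2)oc2c(OCc3ccccc3)c(OCc3ccccc3)ccc12 | intermediate
7 | (2R,3S)-7,8-bis(benzyloxy)-2-[3,4-bis(benzyloxy)phenyl]-3-hydroxychroman-4-one (2,3-cis) | O=C1c2ccc(OCc3ccccc3)c(OCc3ccccc3)c2O[C@H](c2ccc(OCc3ccccc3)c(OCc3ccccc3)c2)[C@@H]1O | intermediate (not isolated)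
8 | (2R,3R,4R)-7,8-bis(benzyloxy)-2-[3,4-bis(benzyloxy)phenyl]chromane-3,4-diol (tetra-O-benzylmelacacidin; 2,3-cis-3,4-cis) | O[C@@H]1c2ccc(OCc3ccccc3)c(OCc3ccccc3)c2O[C@H](c2ccc(OCc3ccccc3)c(OCc3ccccc3)c2)[C@@H]1O | intermediate
9 | (2R,3S,4S)-4-(benzylsulfanyl)-7,8-bis(benzyloxy)-2-[3,4-bis(benzyloxy)phenyl]chroman-3-ol (2,3-cis-3,4-trans; 4β-SBn) | c1ccccc1CS[C@H]1c2ccc(OCc3ccccc3)c(OCc3ccccc3)c2O[C@H](c2ccc(OCc3ccccc3)c(OCc3ccccc3)c2)[C@@H]1O | intermediate
10 | 4-(benzyloxy)benzaldehyde | O=Cc1ccc(OCc2ccccc2)cc1 | starting material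
11 | (E)-1-[3,4-bis(benzyloxy)-2-hydroxyphenyl]-3-[4-(benzyloxy)phenyl]prop-2-en-1-one | O=C(/C=C/c1ccc(OCc2ccccc2)cc1)c1ccc(OCc2ccccc2)c(OCc2ccccc2)c1O | intermediate (not isolated)
12 | rac-(2R,3R)-7,8-bis(benzyloxy)-2-[4-(benzyloxy)phenyl]-3-hydroxychroman-4-one (2,3-trans; racemic, one enantiomer drawn) | O=C1c2ccc(OCc3ccccc3)c(OCc3ccccc3)c2O[C@H](c2ccc(OCc3ccccc3)cc2)[C@H]1O | intermediate (not isolated)
13 | 7,8-bis(benzyloxy)-2-[4-(benzyloxy)phenyl]-3-hydroxy-4H-chromen-4-one | O=c1c(O)c(-c2ccc(OCc3ccccc3)cc2)oc2c(OCc3ccccc3)c(OCc3ccccc3)ccc12 | intermediate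
14 | (2R,3S)-7,8-bis(benzyloxy)-2-[4-(benzyloxy)phenyl]-3-hydroxychroman-4-one (2,3-cis) | O=C1c2ccc(OCc3ccccc3)c(OCc3ccccc3)c2O[C@H](c2ccc(OCc3ccccc3)cc2)[C@@H]1O | intermediate (not isolated)
15 | (2R,3R,4R)-7,8-bis(benzyloxy)-2-[4-(benzyloxy)phenyl]chromane-3,4-diol (tri-O-benzylteracacidin; 2,3-cis-3,4-cis) | O[C@@H]1c2ccc(OCc3ccccc3)c(OCc3ccccc3)c2O[C@H](c2ccc(OCc3ccccc3)cc2)[C@@H]1O | intermediate
16 | (2R,3R,4R)-7,8-bis(benzyloxy)-2-[4-(benzyloxy)phenyl]-6-{(2R,3R,4R)-7,8-bis(benzyloxy)-2-[3,4-bis(benzyloxy)phenyl]-3-hydroxychroman-4-yl}chromane-3,4-diol (hepta-O-benzyl ether of the target; upper unit 4β-aryl, whose C4 descriptor reads R here and S in 17 by CIP ranking only) | c1ccccc1COc1ccc(cc1)[C@H]1Oc2c(cc([C@H]3c4ccc(OCc5ccccc5)c(OCc5ccccc5)c4O[C@H](c4ccc(OCc5ccccc5)c(OCc5ccccc5)c4)[C@@H]3O)c(OCc3ccccc3)c2OCc2ccccc2)[C@@H](O)[C@H]1O | intermediate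
17 | (2R,3R,4R)-6-[(2R,3R,4S)-2-(3,4-dihydroxyphenyl)-3,7,8-trihydroxychroman-4-yl]-2-(4-hydroxyphenyl)chromane-3,4,7,8-tetrol (CNP0174688.1) | Oc1ccc([C@H]2Oc3c(cc([C@H]4c5ccc(O)c(O)c5O[C@H](c5ccc(O)c(O)c5)[C@@H]4O)c(O)c3O)[C@@H](O)[C@H]2O)cc1 | target

**Step count and risks**
Total step count: 8 (steps 2 and 5 are one-pot operations). Longest linear sequence: 6 steps (1, 2, 3, 4, 7, 8); the lower-unit branch is steps 1, 5, 6.

The three steps most likely to fail:

Step 3 (the proposed new hydrogenation, upper unit). The flavonol may bind ruthenium as a chelating flavonolate and stall the catalyst, 7 may epimerise at C3 before the ketone is reduced, or the enantioselectivity may be low. The fallback uses known chemistry and sets out from 6: heterogeneous hydrogenation over Raney Ni (H2 80 bar, EtOH/THF, 60 °C), the classical all-cis reduction of flavonols to 2,3-cis-3,4-cis-flavan-3,4-diols, gives racemic tetra-O-benzylmelacacidin F1. This is resolved by preparative HPLC on an amylose tris(3,5-dimethylphenylcarbamate) phase; the (2R,3R,4R) enantiomer is 8, where the route is rejoined.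

Step 6 (the same new hydrogenation, lower unit). The risks are the same as in step 3. The fallback uses known chemistry and sets out from 13: Raney Ni hydrogenation as above gives racemic tri-O-benzylteracacidin F2. This is not resolved but taken as such into the silver-promoted coupling with enantiopure 9, so that the upper unit acts as the resolving handle. The two diastereomeric dimers are separated on silica; the unwanted one is the dimer built on the (2S,3S,4S) lower unit F3, and the other is 16, where the route is rejoined.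

Step 7 (interflavanyl coupling). The benzylated pyrogallol-type ring A of 15 is only a moderate nucleophile, so O-alkylation by its 3-OH or 4-OH and self-condensation of 9 can compete. The fallback is an unprotected biomimetic endgame that sets out from 8 and 15. Hydrogenolysis of 8 (H2, Pd(OH)2/C, THF/MeOH) gives melacacidin F4, and thiolysis (BnSH, AcOH, EtOH, reflux) turns it into 4β-benzylsulfanylepimesquitol F5. Hydrogenolysis of 15 gives teracacidin F6. AgBF4 in THF at 0 °C then couples F5 with an excess of F6, whose free phenolic ring A is the more nucleophilic partner. This gives 17 directly, so the route is rejoined at 17 and step 8 falls away.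

**Further compounds**
F1 | step 3 | racemic (2R*,3R*,4R*)-7,8-bis(benzyloxy)-2-[3,4-bis(benzyloxy)phenyl]chromane-3,4-diol (8 together with its enantiomer) | O[C@@H]1c2ccc(OCc3ccccc3)c(OCc3ccccc3)c2O[C@H](c2ccc(OCc3ccccc3)c(OCc3ccccc3)c2)[C@@H]1O.O[C@H]1c2ccc(OCc3ccccc3)c(OCc3ccccc3)c2O[C@@H](c2ccc(OCc3ccccc3)c(OCc3ccccc3)c2)[C@H]1O
F2 | step 6 | racemic (2R*,3R*,4R*)-7,8-bis(benzyloxy)-2-[4-(benzyloxy)phenyl]chromane-3,4-diol (15 together with its enantiomer) | O[C@@H]1c2ccc(OCc3ccccc3)c(OCc3ccccc3)c2O[C@H](c2ccc(OCc3ccccc3)cc2)[C@@H]1O.O[C@H]1c2ccc(OCc3ccccc3)c(OCc3ccccc3)c2O[C@@H](c2ccc(OCc3ccccc3)cc2)[C@H]1O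
F3 | step 6 | (2S,3S,4S)-7,8-bis(benzyloxy)-2-[4-(benzyloxy)phenyl]-6-{(2R,3R,4R)-7,8-bis(benzyloxy)-2-[3,4-bis(benzyloxy)phenyl]-3-hydroxychroman-4-yl}chromane-3,4-diol (diastereomer of 16 built on the enantiomer of 15) | c1ccccc1COc1ccc(cc1)[C@@H]1Oc2c(cc([C@H]3c4ccc(OCc5ccccc5)c(OCc5ccccc5)c4O[C@H](c4ccc(OCc5ccccc5)c(OCc5ccccc5)c4)[C@@H]3O)c(OCc3ccccc3)c2OCc2ccccc2)[C@H](O)[C@@H]1O
F4 | step 7 | (2R,3R,4R)-2-(3,4-dihydroxyphenyl)chromane-3,4,7,8-tetrol (melacacidin) | O[C@@H]1c2ccc(O)c(O)c2O[C@H](c2ccc(O)c(O)c2)[C@@H]1O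
F5 | step 7 | (2R,3S,4S)-4-(benzylsulfanyl)-2-(3,4-dihydroxyphenyl)chromane-3,7,8-triol (4β-benzylsulfanylepimesquitol) | c1ccccc1CS[C@H]1c2ccc(O)c(O)c2O[C@H](c2ccc(O)c(O)c2)[C@@H]1O
F6 | step 7 | (2R,3R,4R)-2-(4-hydroxyphenyl)chromane-3,4,7,8-tetrol (teracacidin) | O[C@@H]1c2ccc(O)c(O)c2O[C@H](c2ccc(O)cc2)[C@@H]1O
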